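The decalin is cut at the C9–C10 bond of ring B (spongian numbering: C9 carries the formyl carbon C11, C10 the angular methyl, C8 the dihydrofuran). The precursor is monocyclic: ring A with an exocyclic methylene at C10, its C5 stereocentre made enzymatically, and a 3-oxopentanoate chain. A Lewis acid turns the methylene into the C10 cation, which the β-keto ester enol captures at C9; one operation closes ring B, builds the C10 quaternary centre and sets C9. The step exploits the 1,3-relation of C11 to C8: a temporary C8 ketone makes C9 nucleophilic and later becomes the radical site that takes up a ready-made chiral butenolide, the precursor of the acetoxydihydrofuran.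

Key step: step 3

Assumption: 1 and 8 are taken as catalogue compounds (8 is the mirror image of the common (−)-menthol-derived butenolide and is made the same way from (+)-menthol); atom labels follow spongian numbering (C15 acetal carbon, C16 enol ether carbon, C12 the CH2OAc carbon), and "11-X-driman-8α-yl" means the trans-decalin of the target bonded through C8 on its equatorial α face, with XCH2 on C9.

Step 1
Reactants: 1 (E)-geranylacetone
Product: 2 (S)-γ-dihydroionone
Conditions: squalene–hopene cyclase variant engineered for monocyclisation (E. coli whole cells), citrate buffer pH 6, SDS, 30 °C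
Reagents that add atoms: none
Why: Enzymatic cation–olefin monocyclisation by a protonation-initiated terpene cyclase: the active-site acid protonates the terminal alkene of the chair-folded chain, ring A closes, and loss of a methyl proton from the C10 cation gives the exocyclic alkene; the enzyme-imposed fold should set C5 as (S), the natural drimane configuration.

Step 2
Reactants: 2 (S)-γ-dihydroionone
Product: 3 methyl 5-[(1S)-2,2-dimethyl-6-methylidenecyclohexyl]-3-oxopentanoate
Conditions: NaH, (MeO)2CO, THF, reflux; then AcOH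
Reagents that add atoms: dimethyl carbonate, COC(=O)OC
Why: Claisen-type C-acylation of the methyl ketone at its methyl group, driven by formation of the stabilised β-keto ester enolate; no stereocentre is touched.

Step 3
Reactants: 3 methyl 5-[(1S)-2,2-dimethyl-6-methylidenecyclohexyl]-3-oxopentanoate
Product: 4 methyl (1R,4aS,8aS)-5,5,8a-trimethyl-2-oxodecahydronaphthalene-1-carboxylate
Conditions: SnCl4 (2 equiv), CH2Cl2, −78 to 0 °C
Reagents that add atoms: none
Why: SnCl4 chelates the β-keto ester as its enol and the acid so released protonates the exocyclic methylene in the Markovnikov sense, which completes the angular methyl group and leaves a tertiary cation at C10; the enol carbon C9 then bonds to C10. The closest known reaction type is the Lewis acid-promoted cation–olefin cyclisation terminated by a β-keto ester enol. Ring B closes by C9–C10 bond formation, a six-membered closure in which the enol double bond C8=C9 lies inside the new ring and the trigonal cation is attacked through a chair-like transition state. C10 is controlled by the existing C5 centre, whose equatorial C6 chain delivers C9 so that the new bond is equatorial and the methyl group axial and anti to H-5 (trans-decalin), and C9 settles with the ester equatorial because the β-keto ester equilibrates through its enol. The step needs C- over O-alkylation, which the reversibility of O-alkylation under SnCl4 should secure, and ring closure faster than loss of H-5 from the cation, which would erase the C5 centre; the internal nucleophile and the low temperature should favour closure.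

Step 4
Reactants: 4 methyl (1R,4aS,8aS)-5,5,8a-trimethyl-2-oxodecahydronaphthalene-1-carboxylate
Product: 5 methyl albicanate [methyl (1S,4aS,8aS)-5,5,8a-trimethyl-2-methylidenedecahydronaphthalene-1-carboxylate]
Conditions: Ph3PCH3Br, KOtBu, toluene, 90 °C
Reagents that add atoms: methyltriphenylphosphonium bromide, C[P+](c1ccccc1)(c1ccccc1)c1ccccc1.[Br-]
Why: Wittig methylenation of the C8 ketone; the flanking angular methyl group disfavours enolisation toward C9, so olefination should prevail and C9 keeps its equatorial ester.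

Step 5
Reactants: 5 methyl albicanate
Product: 6 (+)-albicanol {[(1S,4aS,8aS)-5,5,8a-trimethyl-2-methylidenedecahydronaphthalen-1-yl]methanol}
Conditions: LiAlH4, THF, 0 °C to rt
Reagents that add atoms: none
Why: Hydride reduction of the ester to the primary alcohol (C11); no stereocentre is affected.

Step 6
Reactants: 6 (+)-albicanol
Product: 7 albicanol tert-butyldiphenylsilyl ether
Conditions: TBDPSCl, imidazole, DMF, rt
Reagents that add atoms: tert-butyl(chloro)diphenylsilane, CC(C)(C)[Si](Cl)(c1ccccc1)c1ccccc1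
Why: Silyl ether formation; this silyl group should survive the later acid acetolysis and be removable with buffered fluoride.

Step 7
Reactants: 7 albicanol tert-butyldiphenylsilyl ether; 8 (5S)-5-[(1S,2R,5S)-menthyloxy]furan-2(5H)-one
Product: 9 (4R,5S)-4-[11-(tert-butyldiphenylsilyloxy)driman-8α-yl]-5-[(1S,2R,5S)-menthyloxy]dihydrofuran-2(3H)-one
Conditions: Fe(acac)3 (30 mol %), PhSiH3, 8 (3 equiv), EtOH/ethylene glycol, 60 °C
Reagents that add atoms: none
Why: Metal-hydride hydrogen atom transfer Giese addition: H-atom transfer to the exocyclic methylene completes the C8 methyl group and gives the tertiary C8 radical, which should add to the butenolide β-carbon (C14) from the equatorial side of ring B, away from the axial angular methyl, and on the butenolide face anti to the menthyloxy group, setting C8 and C14.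

Step 8
Reactants: 9 (4R,5S)-4-[11-(tert-butyldiphenylsilyloxy)driman-8α-yl]-5-[(1S,2R,5S)-menthyloxy]dihydrofuran-2(3H)-one
Product: 11 (3R,4R,5S)-4-[11-(tert-butyldiphenylsilyloxy)driman-8α-yl]-3-(hydroxymethyl)-5-[(1S,2R,5S)-menthyloxy]dihydrofuran-2(3H)-one, via lithium lactone enolate 10 (not isolated)
Conditions: LiN(iPr)2, THF, −78 °C; then monomeric CH2O, −78 to −20 °C; aq. NH4Cl
Reagents that add atoms: formaldehyde, C=O
Why: Enolate aldol reaction (α-hydroxymethylation) at the only α-methylene of the lactone (C13); formaldehyde should enter trans to the bulky C14 substituent, and this centre becomes sp2 again in step 11.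

Step 9
Reactants: 11 (3R,4R,5S)-4-[11-(tert-butyldiphenylsilyloxy)driman-8α-yl]-3-(hydroxymethyl)-5-[(1S,2R,5S)-menthyloxy]dihydrofuran-2(3H)-one
Product: 12 (3R,4R,5S)-5-acetoxy-3-(acetoxymethyl)-4-[11-(tert-butyldiphenylsilyloxy)driman-8α-yl]dihydrofuran-2(3H)-one
Conditions: Ac2O, cat. H2SO4, CH2Cl2, 0 °C
Reagents that add atoms: acetic anhydride, CC(=O)OC(C)=O
Why: Acid-catalysed acetolysis of the menthyl acetal through the C15 oxocarbenium ion together with O-acetylation of the primary alcohol; acetate should add trans to the large C14 substituent, and the exchange is done here because no enol ether is yet present.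

Step 10
Reactants: 12 (3R,4R,5S)-5-acetoxy-3-(acetoxymethyl)-4-[11-(tert-butyldiphenylsilyloxy)driman-8α-yl]dihydrofuran-2(3H)-one
Product: 14 crude C16 lactol of 12 [5-acetoxy-3-(acetoxymethyl)-4-(11-silyloxydriman-8α-yl)tetrahydrofuran-2-ol; both C16 epimers], via O-boryl lactol 13 (not isolated)
Conditions: Sia2BH [bis(3-methylbutan-2-yl)borane], THF, 0 °C to rt; then pH 7 buffer, 0 °C; used at once
Reagents that add atoms: none
Why: Chemoselective dialkylborane reduction of a γ-lactone to the lactol, a reagent type that leaves acetate esters and silyl ethers untouched; the new hemiacetal centre is of no consequence because C16 becomes sp2 in step 11.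

Step 11
Reactants: 14 crude C16 lactol of 12
Product: 16 (2R,3S)-4-(acetoxymethyl)-3-[11-(tert-butyldiphenylsilyloxy)driman-8α-yl]-2,3-dihydrofuran-2-yl acetate, via anomeric mesylate 15 (not isolated)
Conditions: MsCl, Et3N, CH2Cl2, −20 °C to rt
Reagents that add atoms: none
Why: Lactol dehydration by O-mesylation and amine-induced elimination (glycal-type enol ether formation); only C13 carries a hydrogen next to C16, so the C13=C16 enol ether should form regiospecifically while the C15 acetate is inert to amine base.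

Step 12
Reactants: 16 (2R,3S)-4-(acetoxymethyl)-3-[11-(tert-butyldiphenylsilyloxy)driman-8α-yl]-2,3-dihydrofuran-2-yl acetate
Product: 17 (2R,3S)-4-(acetoxymethyl)-3-(11-hydroxydriman-8α-yl)-2,3-dihydrofuran-2-yl acetate
Conditions: Bu4NF, AcOH (1:1), THF, rt
Reagents that add atoms: none
Why: Fluoride cleavage of the silyl ether under buffered, near-neutral conditions that should spare both acetates and the enol ether.

Step 13
Reactants: 17 (2R,3S)-4-(acetoxymethyl)-3-(11-hydroxydriman-8α-yl)-2,3-dihydrofuran-2-yl acetate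
Product: 18 (2R,3S)-4-(acetoxymethyl)-3-[(1R,2R,4aS,8aS)-1-formyl-2,5,5,8a-tetramethyldecahydronaphthalen-2-yl]-2,3-dihydrofuran-2-yl acetate (CNP0170308.1)
Conditions: Dess–Martin periodinane, NaHCO3, CH2Cl2, 0 °C to rt
Reagents that add atoms: none
Why: Dess–Martin oxidation of the primary C11 alcohol to the aldehyde under buffered, non-acidic conditions; the formyl group stays equatorial at C9, its thermodynamic position.

Compound list
1 | (E)-geranylacetone [(5E)-6,10-dimethylundeca-5,9-dien-2-one] | CC(=O)CC/C=C(\C)CCC=C(C)C | starting material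
2 | (S)-γ-dihydroionone [4-[(1S)-2,2-dimethyl-6-methylidenecyclohexyl]butan-2-one] | CC(=O)CC[C@@H]1C(=C)CCCC1(C)C | intermediate
3 | methyl 5-[(1S)-2,2-dimethyl-6-methylidenecyclohexyl]-3-oxopentanoate | COC(=O)CC(=O)CC[C@@H]1C(=C)CCCC1(C)C | intermediate
4 | methyl (1R,4aS,8aS)-5,5,8a-trimethyl-2-oxodecahydronaphthalene-1-carboxylate | O=C1CC[C@H]2C(C)(C)CCC[C@]2(C)[C@H]1C(=O)OC | intermediate
5 | methyl albicanate [methyl (1S,4aS,8aS)-5,5,8a-trimethyl-2-methylidenedecahydronaphthalene-1-carboxylate] | C=C1CC[C@H]2C(C)(C)CCC[C@]2(C)[C@H]1C(=O)OC | intermediate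
6 | (+)-albicanol {[(1S,4aS,8aS)-5,5,8a-trimethyl-2-methylidenedecahydronaphthalen-1-yl]methanol} | C=C1CC[C@H]2C(C)(C)CCC[C@]2(C)[C@H]1CO | intermediate
7 | albicanol tert-butyldiphenylsilyl ether | C=C1CC[C@H]2C(C)(C)CCC[C@]2(C)[C@H]1CO[Si](c3ccccc3)(c4ccccc4)C(C)(C)C | intermediate
8 | (5S)-5-[(1S,2R,5S)-menthyloxy]furan-2(5H)-one | O=C1C=C[C@@H](O[C@@H]2[C@@H](C(C)C)CC[C@H](C)C2)O1 | starting material
9 | (4R,5S)-4-[11-(tert-butyldiphenylsilyloxy)driman-8α-yl]-5-[(1S,2R,5S)-menthyloxy]dihydrofuran-2(3H)-one | O=C1C[C@H]([C@]2(C)CC[C@H]3C(C)(C)CCC[C@]3(C)[C@H]2CO[Si](c4ccccc4)(c5ccccc5)C(C)(C)C)[C@@H](O[C@@H]6[C@@H](C(C)C)CC[C@H](C)C6)O1 | intermediate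
10 | lithium enolate of 9 (enolate across C16–C13) | [Li+].[O-]C1=C[C@H]([C@]2(C)CC[C@H]3C(C)(C)CCC[C@]3(C)[C@H]2CO[Si](c4ccccc4)(c5ccccc5)C(C)(C)C)[C@@H](O[C@@H]6[C@@H](C(C)C)CC[C@H](C)C6)O1 | intermediate
11 | (3R,4R,5S)-4-[11-(tert-butyldiphenylsilyloxy)driman-8α-yl]-3-(hydroxymethyl)-5-[(1S,2R,5S)-menthyloxy]dihydrofuran-2(3H)-one | O=C1[C@@H](CO)[C@H]([C@]2(C)CC[C@H]3C(C)(C)CCC[C@]3(C)[C@H]2CO[Si](c4ccccc4)(c5ccccc5)C(C)(C)C)[C@@H](O[C@@H]6[C@@H](C(C)C)CC[C@H](C)C6)O1 | intermediate
12 | (3R,4R,5S)-5-acetoxy-3-(acetoxymethyl)-4-[11-(tert-butyldiphenylsilyloxy)driman-8α-yl]dihydrofuran-2(3H)-one | O=C1[C@@H](COC(C)=O)[C@H]([C@]2(C)CC[C@H]3C(C)(C)CCC[C@]3(C)[C@H]2CO[Si](c4ccccc4)(c5ccccc5)C(C)(C)C)[C@@H](OC(C)=O)O1 | intermediate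
13 | O-[bis(3-methylbutan-2-yl)boryl] derivative of lactol 14 | CC(C)C(C)B(OC1[C@@H](COC(C)=O)[C@H]([C@]2(C)CC[C@H]3C(C)(C)CCC[C@]3(C)[C@H]2CO[Si](c4ccccc4)(c5ccccc5)C(C)(C)C)[C@@H](OC(C)=O)O1)C(C)C(C)C | intermediate
14 | C16 lactol of 12 [5-acetoxy-3-(acetoxymethyl)-4-(11-silyloxydriman-8α-yl)tetrahydrofuran-2-ol; both C16 epimers] | OC1[C@@H](COC(C)=O)[C@H]([C@]2(C)CC[C@H]3C(C)(C)CCC[C@]3(C)[C@H]2CO[Si](c4ccccc4)(c5ccccc5)C(C)(C)C)[C@@H](OC(C)=O)O1 | intermediate
15 | C16 O-methanesulfonate of lactol 14 | CS(=O)(=O)OC1[C@@H](COC(C)=O)[C@H]([C@]2(C)CC[C@H]3C(C)(C)CCC[C@]3(C)[C@H]2CO[Si](c4ccccc4)(c5ccccc5)C(C)(C)C)[C@@H](OC(C)=O)O1 | intermediate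
16 | (2R,3S)-4-(acetoxymethyl)-3-[11-(tert-butyldiphenylsilyloxy)driman-8α-yl]-2,3-dihydrofuran-2-yl acetate | CC(=O)OCC1=CO[C@H](OC(C)=O)[C@H]1[C@]1(C)CC[C@H]2C(C)(C)CCC[C@]2(C)[C@H]1CO[Si](c3ccccc3)(c4ccccc4)C(C)(C)C | intermediate
17 | (2R,3S)-4-(acetoxymethyl)-3-(11-hydroxydriman-8α-yl)-2,3-dihydrofuran-2-yl acetate | CC(=O)OCC1=CO[C@H](OC(C)=O)[C@H]1[C@]1(C)CC[C@H]2C(C)(C)CCC[C@]2(C)[C@H]1CO | intermediate
18 | (2R,3S)-4-(acetoxymethyl)-3-[(1R,2R,4aS,8aS)-1-formyl-2,5,5,8a-tetramethyldecahydronaphthalen-2-yl]-2,3-dihydrofuran-2-yl acetate (CNP0170308.1) | CC(=O)OCC1=CO[C@H](OC(C)=O)[C@H]1[C@]1(C)CC[C@H]2C(C)(C)CCC[C@]2(C)[C@H]1C=O | target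

Total step count: 13. Longest linear sequence: 13 steps (1 to 18; 8 enters at step 7).

Steps most likely to fail

Step 3. The C10 cation may lose H-5 to give the achiral tetrasubstituted ring alkene, which would cyclise again without stereocontrol and erode optical purity; O-alkylation may also compete. The fallback sets out from 3 and replaces protonation by electrophilic mercuration. Hg(OTf)2 with N,N-dimethylaniline in MeNO2 at −20 °C, followed by aqueous NaCl, should add anti across the exocyclic alkene with ring closure by C9, giving methyl (1R,4aS,8aR)-8a-(chloromercuriomethyl)-5,5-dimethyl-2-oxodecahydronaphthalene-1-carboxylate F1 without a free cation next to C5. NaBH4 in aqueous NaOH then replaces mercury by hydrogen, and the route is rejoined at 4.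

Step 7. Addition of the hindered tertiary radical to the β-substituted butenolide may be slow, so that alkene isomerisation or simple reduction takes over; facial selectivity at C8 could also be incomplete. The fallback sets out from 7 and generates the same radical by photoredox decarboxylation. Mukaiyama hydration (Co(acac)2, PhSiH3, O2, iPrOH) should give 11-(tert-butyldiphenylsilyloxy)driman-8α-ol F2. Acylation with methyl chlorooxoacetate (Et3N, DMAP) gives the tertiary methyl oxalate F3, and CsOH in THF/H2O gives the caesium oxalate F4. Irradiation with blue light in the presence of [Ir(dF(CF3)ppy)2(dtbbpy)]PF6 and 8 in DME/DMF/H2O should then deliver 9.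

Step 10. The acetoxy lactol 14 may collapse by ring opening and loss of acetic acid before it is dehydrated; over-reduction and acetyl migration are further risks. The fallback sets out from 11 and reduces the lactone while C15 still carries the stable menthyl acetal. iBu2AlH at −78 °C gives the lactol diol F5, and PhSO2H with CaCl2 in CH2Cl2 converts the lactol into the anomeric phenyl sulfone F6. Acetolysis (Ac2O, cat. H2SO4, 0 °C) then installs both acetates to give the sulfone diacetate F7. DBU in toluene at 60 °C eliminates benzenesulfinic acid toward C13, and the route is rejoined at 16.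

Further compounds
F1 | step 3 | methyl (1R,4aS,8aR)-8a-(chloromercuriomethyl)-5,5-dimethyl-2-oxodecahydronaphthalene-1-carboxylate | O=C1CC[C@H]2C(C)(C)CCC[C@]2(C[Hg]Cl)[C@H]1C(=O)OC
F2 | step 7 | 11-(tert-butyldiphenylsilyloxy)driman-8α-ol | O[C@]1(C)CC[C@H]2C(C)(C)CCC[C@]2(C)[C@H]1CO[Si](c3ccccc3)(c4ccccc4)C(C)(C)C
F3 | step 7 | 11-(tert-butyldiphenylsilyloxy)driman-8α-yl methyl oxalate | COC(=O)C(=O)O[C@]1(C)CC[C@H]2C(C)(C)CCC[C@]2(C)[C@H]1CO[Si](c3ccccc3)(c4ccccc4)C(C)(C)C
F4 | step 7 | caesium 11-(tert-butyldiphenylsilyloxy)driman-8α-yl oxalate | [Cs+].[O-]C(=O)C(=O)O[C@]1(C)CC[C@H]2C(C)(C)CCC[C@]2(C)[C@H]1CO[Si](c3ccccc3)(c4ccccc4)C(C)(C)C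
F5 | step 10 | C16 lactol of 11 [4-(11-silyloxydriman-8α-yl)-3-(hydroxymethyl)-5-menthyloxytetrahydrofuran-2-ol; both C16 epimers] | OC1[C@@H](CO)[C@H]([C@]2(C)CC[C@H]3C(C)(C)CCC[C@]3(C)[C@H]2CO[Si](c4ccccc4)(c5ccccc5)C(C)(C)C)[C@@H](O[C@@H]6[C@@H](C(C)C)CC[C@H](C)C6)O1
F6 | step 10 | C16 phenyl sulfone from F5 [3-(hydroxymethyl)-5-menthyloxy-2-(phenylsulfonyl)tetrahydrofuran; both C16 epimers] | O=S(=O)(c7ccccc7)C1[C@@H](CO)[C@H]([C@]2(C)CC[C@H]3C(C)(C)CCC[C@]3(C)[C@H]2CO[Si](c4ccccc4)(c5ccccc5)C(C)(C)C)[C@@H](O[C@@H]6[C@@H](C(C)C)CC[C@H](C)C6)O1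
F7 | step 10 | C16 phenyl sulfone diacetate [5-acetoxy-3-(acetoxymethyl)-2-(phenylsulfonyl)tetrahydrofuran; both C16 epimers] | O=S(=O)(c7ccccc7)C1[C@@H](COC(C)=O)[C@H]([C@]2(C)CC[C@H]3C(C)(C)CCC[C@]3(C)[C@H]2CO[Si](c4ccccc4)(c5ccccc5)C(C)(C)C)[C@@H](OC(C)=O)O1
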